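**Retrosynthetic overview**

1. Target 18 comes from triol 17 by oxidation of C17–OH. C17 and the axial 8‑OH come from equatorial addition of a hydroxymethyl‑anion equivalent to the C8 ketone of 15. The 13Z enoate comes from a Negishi coupling with methyl (Z)‑3‑iodobut‑2‑enoate (11), and C11–C12 from α′‑alkylation at C9 of enone 7.
2. Ring B is the six‑membered ring of (1S,5S)‑verbenone (1). Ring A is formed second, in one operation: silyl dienol ether 2 plus acrolein forms C1–C10 and C3–C4 and cleaves the cyclobutane bond C4–C7, a bond of 1 that is not in the target.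
3. Enabling feature: in 18 the quaternary C10 (with C20) and the gem‑dimethyl carbon C4 are both bonded to C5–H, and C10 is β to the oxygen‑bearing C8 of ring B. This is the C4/C5/C6 array of the pinane bicycle: C4 already carries both methyls, is bonded to C5, and is held to C7 (α to C8) by a strained bond, so a radical at C8 releases C4 as a tertiary radical next to C5–H.
4. Stereocontrol: C5 from 1; C10 by attack anti to the gem‑dimethyl bridge (hence trans fusion); C3 in the chair closure; C9 by equilibration next to the C8 ketone; C8 by equatorial attack opposite the axial C20 methyl; 13Z from 11.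

Key step: step 2

Remark: labdane numbering of 18 (C1–C20) is used for all intermediates; 18 belongs to the ent‑labdane series, which is why the (1S,5S) enantiomer of verbenone is the starting material.

**Step 1**
Reactants: 1 (1S,5S)‑(−)‑verbenone
Product: 2 tert‑butyldimethylsilyl dienol ether of verbenone (exocyclic methylene on C10)
Conditions: TBSOTf, Et3N, CH2Cl2, 0 °C to rt
Reagents that add atoms: tert‑butyldimethylsilyl triflate, CC(C)(C)[Si](C)(C)OS(=O)(=O)C(F)(F)F
Why: Soft enolization and O‑silylation of an enone (silyl dienol ether formation); the bridgehead α′‑carbon cannot enolize (Bredt's rule), so only a γ‑hydrogen of the ring methyl (C20) is lost and the C5 stereocenter is untouched.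

**Step 2**
Reactants: 2 silyl dienol ether; 3 acrolein
Product: 5 ring‑A‑closed hydroxy silyl enol ether (C7=C8–OTBS), via Giese adduct 4 (not isolated)
Conditions: Fe(acac)3 (0.3 equiv), PhSiH3, Na2HPO4, EtOH/(CH2OH)2, 0 °C to rt
Reagents that add atoms: none
Why: Proposed new method: hydrogen‑atom transfer from the iron hydride to the exocyclic CH2 of 2 (which becomes the C20 methyl) should give a 1‑siloxyallyl radical over C8–C9–C10 that undergoes Giese addition to acrolein through its tertiary end C10 to give 4 (after reduction and protonation of the α‑formyl radical), and a second hydrogen‑atom transfer to C9 of the regenerated silyl enol ether should give the C8 radical, whose cyclobutylcarbinyl β‑scission breaks C4–C7 and frees the tertiary C4 radical for addition to the aldehyde carbon C3, the alkoxy radical being reduced and protonated. The closest known reaction types are the iron‑mediated reductive coupling of heteroatom‑substituted donor olefins with acrylic acceptors, the ring opening of pinane‑derived cyclobutylcarbinyl radicals and the hydrogen‑atom‑transfer‑initiated radical cyclization of alkenes onto carbonyl groups; new is their union on a siloxydiene, so that two C–C bonds form while one breaks. Ring A closes by 6‑exo‑trig attack of the C4 radical on C3=O through a chair. C10 is set by the gem‑dimethyl bridge of the pinane, which leaves only the face of the methylene bridge open, so C1 comes to lie trans to C4 and the ring fusion is trans (C5 is carried over from 1), and the C3 oxygen should take the equatorial position of the chair, helped by the reversibility of the addition to C=O. The step needs bond formation at C10 and not at C8 of the allyl radical, and no ring opening before the Giese addition: the first is secured by the bridgehead and the OTBS group that flank C8 and by the return of the conjugated silyl enol ether, the second by the allylic delocalization of the first radical, in contrast to the localized C8 radical of the second stage, which should open at once towards the tertiary centre.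

**Step 3**
Reactants: 5 hydroxy silyl enol ether
Product: 6 3‑O‑triethylsilyl ether of 5
Conditions: Et3SiOTf, 2,6‑lutidine, CH2Cl2, −78 °C
Reagents that add atoms: triethylsilyl triflate, CC[Si](CC)(CC)OS(=O)(=O)C(F)(F)F
Why: Silyl ether formation at the hindered secondary alcohol; it masks 3‑OH against the amide base of step 5 and the organozinc of step 8, and the non‑acidic conditions leave the silyl enol ether intact.

**Step 4**
Reactants: 6 bis‑silyl compound
Product: 7 Δ6‑en‑8‑one (3‑OTES)
Conditions: Pd(OAc)2, MeCN, rt
Reagents that add atoms: none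
Why: Saegusa–Ito oxidation: the palladium enolate formed from the regiodefined C7=C8 silyl enol ether can only eliminate a β‑hydride from C6, so one enone should result and C9 is left as the only enolizable α‑carbon.

**Step 5**
Reactants: 7 enone
Product: 8 9‑(2‑bromoethyl) enone (bromoethyl group trans to C20)
Conditions: LiN(i‑Pr)2, THF, −78 °C; then BrCH2CH2OTf, −78 to −30 °C
Reagents that add atoms: 2‑bromoethyl trifluoromethanesulfonate, BrCCOS(=O)(=O)C(F)(F)F
Why: Kinetic α′‑deprotonation of the enone and C‑alkylation of the lithium enolate, the triflate being displaced in preference to bromide; the electrophile should enter anti to the axial C20 methyl (axial attack), giving the kinetic C9 epimer that step 9 corrects.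

**Step 6**
Reactants: 8 bromoethyl enone
Product: 9 saturated bromo ketone (C9 as in 8)
Conditions: H2 (1 atm), 10% Pd/C, EtOAc, rt
Reagents that add atoms: none
Why: Catalytic hydrogenation of the disubstituted enone C=C; the primary bromide and the silyl ether should survive the short neutral reaction, and no stereocenter is formed.

**Step 7**
Reactants: 10 methyl but‑2‑ynoate
Product: 11 methyl (Z)‑3‑iodobut‑2‑enoate
Conditions: NaI, AcOH, 115 °C
Reagents that add atoms: sodium iodide, [Na+].[I-]
Why: Hydroiodination of an ynoate by conjugate addition of iodide and anti protonation, which should give the Z isomer with iodine cis to the ester.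

**Step 8**
Reactants: 9 bromo ketone; 11 methyl (Z)‑3‑iodobut‑2‑enoate
Product: 13 keto enoate carrying the complete side chain (C9 as in 9), via alkylzinc bromide 12 (not isolated)
Conditions: Zn, I2 (cat.), DMA, 70 °C; then 11, PdCl2(dppf) (5 mol %), THF, rt to 40 °C
Reagents that add atoms: none
Why: Negishi coupling: zinc inserts into the primary C–Br bond without touching the ketone, and the sp3–sp2 coupling proceeds with retention at the alkenyl iodide, so the 13Z geometry is taken over from 11.

**Step 9**
Reactants: 13 keto enoate (side chain trans to C20)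
Product: 15 hydroxy keto enoate with the side chain cis to C20, via C9‑equilibrated silyl ether 14 (not isolated)
Conditions: K2CO3 (cat.), MeOH, rt; then aq. HCl to pH 2, rt
Reagents that add atoms: none
Why: Base‑mediated epimerization α to the ketone should move C11 into the equatorial position (cis to C20, the labdane arrangement), and acidic methanolysis then cleaves the triethylsilyl ether.

**Step 10**
Reactants: 15 hydroxy keto enoate
Product: 16 8‑hydroxy‑17‑silyl adduct
Conditions: (i‑PrO)Me2SiCH2MgCl (excess), THF, 0 °C; aq. NH4Cl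
Reagents that add atoms: [(isopropoxy)dimethylsilyl]methylmagnesium chloride, CC(C)O[Si](C)(C)C[Mg]Cl
Why: Grignard addition of a hydroxymethyl‑anion equivalent to the ketone, which should outpace attack at the hindered conjugated ester; axial approach is blocked by the 1,3‑diaxial C20 methyl, so equatorial attack should place C17 equatorial and the 8‑OH axial (cis to C20).

**Step 11**
Reactants: 16 silyl adduct
Product: 17 3,8,17‑triol
Conditions: KF, KHCO3, 30% H2O2, THF/MeOH, rt
Reagents that add atoms: hydrogen peroxide, OO
Why: Tamao oxidation of the alkoxysilyl C–Si bond to C17–OH; the buffered peroxide should not touch the β,β‑disubstituted enoate.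

**Step 12**
Reactants: 17 triol
Product: 18 target
Conditions: [Cu(MeCN)4]OTf (cat.), 2,2′‑bipyridine, TEMPO, N‑methylimidazole, air, MeCN, rt
Reagents that add atoms: none
Why: Cu/TEMPO aerobic alcohol oxidation, selective for the primary C17–OH over the secondary C3–OH and the tertiary C8–OH; it should stop at the α‑hydroxy aldehyde, which is formed last because it is the most sensitive group.

**Compound list**

1 | (1S,5S)‑(−)‑verbenone, (1S,5S)‑4,6,6‑trimethylbicyclo[3.1.1]hept‑3‑en‑2‑one | CC1=CC(=O)[C@H]2C[C@@H]1C2(C)C | starting material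
2 | 2‑(tert‑butyldimethylsilyloxy)‑6,6‑dimethyl‑4‑methylidenebicyclo[3.1.1]hept‑2‑ene, bridgeheads as in 1 | C=C1C=C(O[Si](C)(C)C(C)(C)C)[C@H]2C[C@@H]1C2(C)C | intermediate
3 | acrolein (prop‑2‑enal) | C=CC=O | starting material
4 | 3‑[2‑(tert‑butyldimethylsilyloxy)‑4,6,6‑trimethylbicyclo[3.1.1]hept‑2‑en‑4‑yl]propanal, propanal chain anti to the gem‑dimethyl bridge | O=CCC[C@@]1(C)C=C(O[Si](C)(C)C(C)(C)C)[C@H]2C[C@@H]1C2(C)C | intermediate (not isolated)
5 | 8‑(tert‑butyldimethylsilyloxy)‑4,4,10‑trimethyl‑trans‑bicyclo[4.4.0]dec‑7‑en‑3‑ol (labdane numbers); 3‑OH equatorial and cis to C20, H‑5 trans to C20, C9 = CH2 | C1[C@]2(C)CC[C@@H](O)C(C)(C)[C@H]2CC=C1O[Si](C)(C)C(C)(C)C | intermediate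
6 | 3‑O‑triethylsilyl ether of 5 | C1[C@]2(C)CC[C@@H](O[Si](CC)(CC)CC)C(C)(C)[C@H]2CC=C1O[Si](C)(C)C(C)(C)C | intermediate
7 | 4,4,10‑trimethyl‑3‑(triethylsilyloxy)‑trans‑bicyclo[4.4.0]dec‑6‑en‑8‑one (labdane numbers), configuration as in 5 | C1[C@]2(C)CC[C@@H](O[Si](CC)(CC)CC)C(C)(C)[C@H]2C=CC1=O | intermediate
8 | 9‑(2‑bromoethyl) derivative of 7, bromoethyl group trans to C20 | BrCC[C@@H]1[C@]2(C)CC[C@@H](O[Si](CC)(CC)CC)C(C)(C)[C@H]2C=CC1=O | intermediate
9 | 6,7‑dihydro derivative of 8 (saturated C8 ketone, bromoethyl group trans to C20) | BrCC[C@@H]1[C@]2(C)CC[C@@H](O[Si](CC)(CC)CC)C(C)(C)[C@H]2CCC1=O | intermediate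
10 | methyl but‑2‑ynoate | CC#CC(=O)OC | starting material
11 | methyl (Z)‑3‑iodobut‑2‑enoate | COC(=O)/C=C(/C)I | intermediate
12 | alkylzinc bromide from 9 (C12–ZnBr) | Br[Zn]CC[C@@H]1[C@]2(C)CC[C@@H](O[Si](CC)(CC)CC)C(C)(C)[C@H]2CCC1=O | intermediate (not isolated)
13 | methyl (13Z)‑8‑oxo‑3‑(triethylsilyloxy)‑17‑nor‑ent‑labd‑13‑en‑15‑oate, C9 epimer (side chain trans to C20) | COC(=O)/C=C(/C)CC[C@@H]1[C@]2(C)CC[C@@H](O[Si](CC)(CC)CC)C(C)(C)[C@H]2CCC1=O | intermediate
14 | methyl (13Z)‑8‑oxo‑3‑(triethylsilyloxy)‑17‑nor‑ent‑labd‑13‑en‑15‑oate (side chain cis to C20) | COC(=O)/C=C(/C)CC[C@H]1[C@]2(C)CC[C@@H](O[Si](CC)(CC)CC)C(C)(C)[C@H]2CCC1=O | intermediate (not isolated)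
15 | methyl (3R,5S,9S,10R,13Z)‑3‑hydroxy‑8‑oxo‑17‑norlabd‑13‑en‑15‑oate | COC(=O)/C=C(/C)CC[C@H]1[C@]2(C)CC[C@@H](O)C(C)(C)[C@H]2CCC1=O | intermediate
16 | methyl (13Z)‑3,8‑dihydroxy‑17‑[isopropoxy(dimethyl)silyl]‑ent‑labd‑13‑en‑15‑oate, 8‑OH axial and cis to C20 | COC(=O)/C=C(/C)CC[C@H]1[C@]2(C)CC[C@@H](O)C(C)(C)[C@H]2CC[C@]1(O)C[Si](C)(C)OC(C)C | intermediate
17 | methyl (13Z)‑3,8,17‑trihydroxy‑ent‑labd‑13‑en‑15‑oate, configuration as in 18 | COC(=O)/C=C(/C)CC[C@H]1[C@]2(C)CC[C@@H](O)C(C)(C)[C@H]2CC[C@]1(O)CO | intermediate
18 | methyl (3R,5S,8R,9S,10R,13Z)‑3,8‑dihydroxy‑17‑oxolabd‑13‑en‑15‑oate (ent‑labdane series) | COC(=O)/C=C(/C)CC[C@H]1[C@]2(C)CC[C@@H](O)C(C)(C)[C@H]2CC[C@]1(O)C=O | target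

**Step count**

Total steps: 12. Longest linear sequence: 11 (steps 1–6 and 8–12; step 7 makes the coupling partner).

**Steps most likely to fail**

1. Step 2 (the proposed new method).
   - What may go wrong: ring opening of the first allyl radical before it meets acrolein, or its bond formation at C8; hydrogen‑atom reduction of the radicals outrunning the Giese addition or the 6‑exo closure; loss of the silyl enol ether by solvolysis before the second hydrogen‑atom transfer; poor facial selectivity at C3.
   - Fallback with known chemistry, setting out from 1 and returning at 7: Cu‑catalysed conjugate addition of [2‑(1,3‑dioxolan‑2‑yl)ethyl]magnesium bromide to 1 (CuBr·SMe2, Me3SiCl, THF, −40 °C) should give, anti to the gem‑dimethyl bridge, the ketone acetal F1. Me3SiI (from Me3SiCl/NaI, MeCN, 0 °C) should open the cyclobutane at C4–C7 and cleave the acetal, giving after aqueous work‑up the tertiary iodide keto aldehyde F2, used crude. Bu3SnH/AIBN (PhH, 80 °C, slow addition) should close ring A by 6‑exo radical cyclization of the C4 radical onto the aldehyde to give the hydroxy ketone F3. Et3SiOTf/2,6‑lutidine should give the silyl ether F4. IBX (DMSO/PhMe, 70 °C) can only dehydrogenate towards C6 because C10 is quaternary, and should give 7.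

2. Step 5.
   - What may go wrong: O‑alkylation of the hindered enolate by the triflate; proton transfer between product and enolate followed by intramolecular displacement of bromide (cyclopropane formation); competing γ‑deprotonation at C5.
   - Fallback, setting out from 7 and returning at 14: alkylation of the same lithium enolate with allyl bromide should give the allyl enone F5. Conjugate reduction with [(Ph3P)CuH]6 followed by NaOMe/MeOH equilibration at C9 should give the allyl ketone F6. OsO4 (cat.)/NaIO4 (Lemieux–Johnson cleavage) should give the aldehyde F7. NaBH4 (MeOH, −78 °C) should reduce only the aldehyde, giving the alcohol F8. CBr4/PPh3 (Appel reaction) should give the bromide F9. Negishi coupling of F9 with 11 under the conditions of step 8 should give 14 directly, which is then desilylated as in step 9.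

3. Step 10.
   - What may go wrong: enolization of the hindered C8 ketone by the Grignard reagent, competing attack at the methyl ester, or erosion of the equatorial facial selectivity.
   - Fallback, setting out from 15 and returning at 17: Corey–Chaykovsky reaction with the ylide from Me3SI and KN(SiMe3)2 (THF, 0 °C), which does not attack esters and should deliver CH2 equatorially, gives the spiro‑epoxide F10. CsOAc/18‑crown‑6 (DMF, 90 °C) should open it at the primary carbon C17 to give the hydroxy acetate F11. K2CO3/MeOH should then give 17.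

**Further compounds**

F1 | step 2 | 4‑[2‑(1,3‑dioxolan‑2‑yl)ethyl]‑4,6,6‑trimethylbicyclo[3.1.1]heptan‑2‑one, new chain anti to the gem‑dimethyl bridge | O1CCOC1CC[C@@]3(C)CC(=O)[C@H]2C[C@@H]3C2(C)C
F2 | step 2 | 3‑[2‑(2‑iodopropan‑2‑yl)‑1‑methyl‑5‑oxocyclohexyl]propanal, iodopropyl group and propanal chain trans | O=CCC[C@@]1(C)CC(=O)CC[C@@H]1C(C)(C)I
F3 | step 2 | 3‑hydroxy‑4,4,10‑trimethyl‑trans‑bicyclo[4.4.0]decan‑8‑one (labdane numbers), 3‑OH equatorial | C1[C@]2(C)CC[C@@H](O)C(C)(C)[C@H]2CCC1=O
F4 | step 2 | 3‑O‑triethylsilyl ether of F3 | C1[C@]2(C)CC[C@@H](O[Si](CC)(CC)CC)C(C)(C)[C@H]2CCC1=O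
F5 | step 5 | 9‑allyl derivative of 7, allyl group trans to C20 | C=CC[C@@H]1[C@]2(C)CC[C@@H](O[Si](CC)(CC)CC)C(C)(C)[C@H]2C=CC1=O
F6 | step 5 | saturated 9‑allyl ketone, allyl group cis to C20 | C=CC[C@H]1[C@]2(C)CC[C@@H](O[Si](CC)(CC)CC)C(C)(C)[C@H]2CCC1=O
F7 | step 5 | C12 aldehyde from F6 | O=CC[C@H]1[C@]2(C)CC[C@@H](O[Si](CC)(CC)CC)C(C)(C)[C@H]2CCC1=O
F8 | step 5 | C12 alcohol from F7 | OCC[C@H]1[C@]2(C)CC[C@@H](O[Si](CC)(CC)CC)C(C)(C)[C@H]2CCC1=O
F9 | step 5 | C12 bromide, the C9 epimer of 9 (bromoethyl group cis to C20) | BrCC[C@H]1[C@]2(C)CC[C@@H](O[Si](CC)(CC)CC)C(C)(C)[C@H]2CCC1=O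
F10 | step 10 | methyl (13Z)‑8,17‑epoxy‑3‑hydroxy‑ent‑labd‑13‑en‑15‑oate, epoxide oxygen axial and cis to C20 | COC(=O)/C=C(/C)CC[C@H]1[C@]2(C)CC[C@@H](O)C(C)(C)[C@H]2CC[C@]13CO3
F11 | step 10 | methyl (13Z)‑17‑acetoxy‑3,8‑dihydroxy‑ent‑labd‑13‑en‑15‑oate | COC(=O)/C=C(/C)CC[C@H]1[C@]2(C)CC[C@@H](O)C(C)(C)[C@H]2CC[C@]1(O)COC(C)=O
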